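Alder is cedar's neighbour: the charges match, except that added ligand goes from 0.35 mM to 1.0 mM.

| flask | starting material | second substrate | free catalyst | added ligand | time |
|---|---|---|---|---|---|
| cedar | 1.0 mM | 2.00 mM | 0.12 mM | 0.35 mM | 25 s |
| alder | 1.0 mM | 2.00 mM | 0.12 mM | 1.0 mM | 25 s |

    starting material + free catalyst ⇌ catalyst intermediate A (K1 = 1060 M⁻¹, k1 = 1800 M⁻¹ s⁻¹)
    catalyst intermediate A → free catalyst + target (k2 = 34.0 s⁻¹)
    second substrate + free catalyst ⇌ catalyst intermediate B (K3 = 733 M⁻¹, k3 = 2150 M⁻¹ s⁻¹)
    catalyst intermediate B → free catalyst + second product (k4 = 0.331 s⁻¹)
    free catalyst + added ligand ⇌ idle complex, settled at all times (K5 = 9200 M⁻¹)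
    free catalyst → spent catalyst (k6 = 0.0711 s⁻¹)

1. which of these there is most of at the end, counted by the starting material in it, cedar (target / catalyst intermediate A / starting material)
2. which of these there is most of at the end, counted by the starting material in it, alder (target / catalyst intermediate A / starting material)
3. amount of the one of these that there is most of at the end, in percent of the starting material charged, cedar
4. amount of the one of these that there is most of at the end, in percent of the starting material charged, alder

First ask which numbers must be good. Catalyst intermediate A goes on at 34.0 s⁻¹ and returns at 1.70 s⁻¹, so nearly all of what binds becomes target. An error in K1 or k2 therefore barely shows, but an error in k1 passes straight into the effective rate constant for starting material, 1710 M⁻¹ s⁻¹.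

Now count each catalyst form as a load, its amount per free catalyst. Catalyst intermediate A carries 0.0504, so it matters little. Catalyst intermediate B carries 1.32, so K3 counts, while k4 is a small addition, 0.331 s⁻¹ beside 2.93 s⁻¹. The idle complex in cedar carries 3.22, more than the other two, so K5 outweighs K3 among the loads.

One over one plus the loads gives 0.179. But the idle complex uses up ligand, so c(added ligand) is really nearer 0.281 mM. Put that back in and go round once more: cedar has a working share, free catalyst over catalyst not yet spent, of 0.202. Alder, by the same two rounds, has 0.0935. In cedar a small relative error in K5 reaches the share at about 0.522 of its size, while one in k1 reaches the effective rate constant at 0.952 of its size, so k1 needs knowing better than K5.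

Step 6 attacks free catalyst, so unspent catalyst decays at k6 times the share. Starting material falls pseudo-first-order at 1710 M⁻¹ s⁻¹ times c(free catalyst), and the time integral of c(free catalyst) is simply the spent catalyst over k6. I reckon 41.8 % starting material left in cedar, hence 58.2 % target, and 64.2 % left in alder.

The forecast makes the same two choices: target at 58 % for cedar and starting material at 64 % for alder, since “the ligand and intermediate B hold free catalyst” low.

The simulation gives target at 58.1 % in cedar and starting material at 64.2 % in alder. In cedar, steps 1 and 2 ran throughout, with 65 % of the turnover of step 2 done by 12.5 s. Meanwhile step 6 brought spent catalyst to 16.4 % then and 30.1 % at 25.0 s, and the working share read at 12.5 s is 0.201. For the neighbour of cedar with 0.20 mM of free catalyst, more ligand is tied up, the share becomes 0.221, and 20.9 % starting material is reckoned to remain. That flask ended with 21.3 % starting material.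

The constants come from no measurement; the flask was simulated.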